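**Retrosynthetic overview**
- Feature used: in ring A (C6–C11) the tertiary carbinol C7 lies γ and C8 lies β to the C10 carbonyl. C7 and C8 can therefore both be carbonyl carbons (C7 methyl ketone, C8 aldehyde) joined reductively, and the surplus C8 oxygen is later expelled by β-elimination once C10 is a ketone.
- Key disconnection C7–C8 by SmI2 pinacol coupling; this is the only ring-forming step (ring A). The last bond made is the C1–O aryl ether (Mitsunobu with umbelliferone).
- The keto aldehyde comes from one double ozonolysis of a diene (isopropenyl → C7 acetyl, allyl → C8 aldehyde); the allyl group is put on the C10 aldehyde by asymmetric allylboration.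
- The chain carbinol C3 is set by olefination, Sharpless epoxidation and hydride opening of a methyl ketone; the acyclic keto aldehyde comes from gem-dimethylation and oxidative ring cleavage of (R)-carvone, whose stereocentre becomes C6.

Key step: step 15

Numbering used: ring A = C6 (CH bearing the side chain), C7 (C(OH)CH3), C8, C9, C10 (C=O), C11 (CMe2); side chain from C6 = C5H2, C4H2, C3(CH3)(OH), C2H2, C1H2–O–aryl.
Assumption: C10 is carried through the key step as a triethylsilyl-protected secondary carbinol (a ketal of a ketone flanked by the quaternary C11 is judged too unreliable to form) and is oxidised to the ketone after the coupling.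

**Route**

Step 1
Reactants: 1 (R)-carvone; 2 iodomethane
Product: 4 6-methylcarvone (C6 epimers), via lithium dienolate 3 (not isolated)
Conditions: LiN(iPr)2 (LDA), THF, −78 °C; MeI, −78 → 0 °C
Reagents that add atoms: iodomethane (2), CI
Why: Kinetic deprotonation at the α′-CH2 gives the cross-conjugated dienolate, which is C-methylated (enolate alkylation); the new centre is quaternised in step 2, so its configuration does not matter.

Step 2
Reactants: 4 6-methylcarvone; 2 iodomethane
Product: 6 (S)-6,6-dimethylcarvone, via lithium dienolate 5 (not isolated)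
Conditions: LiN(iPr)2, THF, −78 °C; MeI, DMPU, −78 °C → rt
Reagents that add atoms: iodomethane (2), CI
Why: A second enolate alkylation at the same α′-carbon installs the gem-dimethyl group (future C11) next to the carvone stereocentre (future C6), which is not enolisable and stays intact.

Step 3
Reactants: 6 (S)-6,6-dimethylcarvone
Product: 7 epoxy ketone
Conditions: 30% H2O2, NaOH (cat.), MeOH, 0 °C
Reagents that add atoms: hydrogen peroxide, OO
Why: Weitz–Scheffer nucleophilic epoxidation attacks only the electron-poor enone C=C (hydroperoxide adds to the unhindered β-carbon) and leaves the isopropenyl group alone; the epoxide configuration is immaterial.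

Step 4
Reactants: 7 epoxy ketone
Product: 9 cyclic 1,2-diol (diastereomers), via epoxy alcohol 8 (not isolated)
Conditions: LiAlH4, THF, 0 °C → reflux; aqueous NaOH work-up
Reagents that add atoms: none
Why: Hydride reduces the ketone and then opens the trisubstituted epoxide by SN2 attack at its secondary carbon, so oxygen stays on the methyl-bearing carbon and a vicinal secondary/tertiary diol results (both carbinol carbons become carbonyls next, so their configuration is irrelevant).

Step 5
Reactants: 9 cyclic 1,2-diol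
Product: 10 keto aldehyde (3S)-2,2-dimethyl-6-oxo-3-(prop-1-en-2-yl)heptanal
Conditions: NaIO4, THF/H2O (pH 7), rt
Reagents that add atoms: none
Why: Periodate glycol cleavage gives a non-enolisable neopentylic aldehyde (future C10) and a methyl ketone (future C3 with its methyl) without touching the alkene or the stereocentre.

Step 6
Reactants: 11 allylmagnesium bromide; 12 triisopropyl borate; 13 diisopropyl D-(−)-tartrate
Product: 15 (S,S)-tartrate allylboronate, via allylboronic acid 14 (not isolated)
Conditions: 11, B(OiPr)3, Et2O, −78 °C; aq. HCl; then D-(−)-DIPT, MgSO4, Et2O, rt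
Reagents that add atoms: allylmagnesium bromide (11), C=CC[Mg]Br; triisopropyl borate (12), CC(C)OB(OC(C)C)OC(C)C; diisopropyl D-tartrate (13), CC(C)OC(=O)[C@@H](O)[C@H](O)C(=O)OC(C)C
Why: Standard preparation of a tartrate allylboronate: Grignard addition to the borate, hydrolysis, and esterification with the tartrate diol under dehydrating conditions.

Step 7
Reactants: 10 keto aldehyde; 15 (S,S)-tartrate allylboronate
Product: 16 (5S,7R)-7-hydroxy-6,6-dimethyl-5-(prop-1-en-2-yl)dec-9-en-2-one
Conditions: 15, 4 Å molecular sieves, toluene, −78 °C; aq. NaOH work-up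
Reagents that add atoms: (S,S)-tartrate allylboronate (15), C=CCB1O[C@H](C(=O)OC(C)C)[C@@H](C(=O)OC(C)C)O1
Why: Roush asymmetric allylboration through a chair six-membered transition state, in which the (S,S)-tartrate should deliver allyl to the Re face of the aldehyde and give the (R)-carbinol at future C10; allylboronates do not add to ketones, so the methyl ketone survives, and any minor C10 epimer is a separable diastereomer.

Step 8
Reactants: 16 hydroxy ketone; 17 triethyl phosphonoacetate
Product: 18 ethyl (2E,6S,8R)-8-hydroxy-3,7,7-trimethyl-6-(prop-1-en-2-yl)undeca-2,10-dienoate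
Conditions: NaH, (EtO)2P(O)CH2CO2Et, THF, 0 °C → reflux
Reagents that add atoms: triethyl phosphonoacetate (17), CCOC(=O)CP(=O)(OCC)OCC
Why: Horner–Wadsworth–Emmons olefination of the methyl ketone under thermodynamic control should favour the (E)-trisubstituted enoate (minor Z isomer removed by chromatography); the stabilised phosphonate anion is too weak a base to disturb the free hydroxyl.

Step 9
Reactants: 18 (E)-enoate
Product: 19 (2E,6S,8R)-3,7,7-trimethyl-6-(prop-1-en-2-yl)undeca-2,10-diene-1,8-diol
Conditions: i-Bu2AlH, CH2Cl2, −78 °C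
Reagents that add atoms: none
Why: Excess i-Bu2AlH reduces the conjugated ester in 1,2-fashion to the (E)-allylic alcohol; the isolated alkenes are inert.

Step 10
Reactants: 19 allylic alcohol
Product: 20 (2R,3R)-2,3-epoxy alcohol
Conditions: Ti(OiPr)4 (10 mol%), D-(−)-DET (12 mol%), t-BuOOH, 4 Å molecular sieves, CH2Cl2, −20 °C
Reagents that add atoms: tert-butyl hydroperoxide, CC(C)(C)OO
Why: Sharpless asymmetric epoxidation is directed by the allylic hydroxyl, so only the trisubstituted allylic alkene reacts; with D-(−)-DET an (E)-3,3-disubstituted allylic alcohol gives the (2R,3R)-epoxide (mirror image of the geraniol/L-tartrate case), which fixes the chain carbinol carbon C3.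

Step 11
Reactants: 20 epoxy alcohol
Product: 21 (3R,6S,8R)-3,7,7-trimethyl-6-(prop-1-en-2-yl)undec-10-ene-1,3,8-triol
Conditions: NaAlH2(OCH2CH2OMe)2 (Red-Al), THF, 0 °C → rt
Reagents that add atoms: none
Why: The aluminate bound to the primary alkoxide delivers hydride intramolecularly to C2 of the 2,3-epoxy alcohol (also the less substituted epoxide carbon), giving the 1,3-diol with the tertiary C3–O bond and its (R) configuration untouched.

Step 12
Reactants: 21 triol
Product: 22 primary tert-butyldiphenylsilyl ether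
Conditions: t-BuPh2SiCl, imidazole, DMAP (cat.), CH2Cl2, 0 °C
Reagents that add atoms: tert-butyldiphenylsilyl chloride, CC(C)(C)[Si](Cl)(c1ccccc1)c1ccccc1
Why: The bulky silyl chloride reacts only with the unhindered primary hydroxyl and leaves the neopentylic secondary and the tertiary hydroxyl free.

Step 13
Reactants: 22 silyl ether diol
Product: 23 bis(triethylsilyl) ether diene
Conditions: Et3SiOTf, 2,6-lutidine, CH2Cl2, −78 → 0 °C
Reagents that add atoms: triethylsilyl triflate, CC[Si](CC)(CC)OS(=O)(=O)C(F)(F)F
Why: The silyl triflate is reactive enough to silylate both the hindered secondary C10 hydroxyl and the tertiary C3 hydroxyl.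

Step 14
Reactants: 23 diene
Product: 25 keto aldehyde (3R,5R,8R)-5-acetyl-10-(tert-butyldiphenylsilyloxy)-4,4,8-trimethyl-3,8-bis(triethylsilyloxy)decanal, via bis-ozonide 24 (not isolated)
Conditions: O3, CH2Cl2, −78 °C; PPh3, −78 °C → rt
Reagents that add atoms: ozone, [O-][O+]=O
Why: Ozonolysis cleaves the terminal vinyl group to the C8 aldehyde and the isopropenyl group to the C7 methyl ketone in one operation; neutral reductive work-up avoids epimerisation of C6 (now α to the ketone), and the crude keto aldehyde is used at once.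

Step 15
Reactants: 25 keto aldehyde
Product: 26 ring A cis-7,8-diol (C7–OH, C8–OH, C10–OSiEt3 and the C6 side chain all on one face)
Conditions: SmI2 (3 equiv), t-BuOH (2 equiv), THF (0.01 M), −78 → −20 °C; aq. NaHCO3
Reagents that add atoms: none
Why: SmI2 transfers one electron to the more easily reduced C8 aldehyde, the ketyl radical (bound to trivalent samarium) adds to the samarium-coordinated C7 ketone carbon, and a second electron transfer gives the samarium diolate, protonated on work-up. The closest known reaction type is the SmI2-mediated intramolecular ketone–aldehyde pinacol coupling of 1,6-dicarbonyl compounds to cis-cyclohexane-1,2-diols. Ring A closes in the 6-exo-trig mode (C8 radical onto C7=O, the C7–O bond exocyclic to the new ring). C8 should be set cis to C7–O because both oxygens sit on one samarium centre in the cyclic transition state; C7 should be set relative to C6 by a chair in which the C6 side chain and C10–OSiEt3 are equatorial and the C7 oxygen is axial, since the alternative places the C7 methyl 1,3-diaxial to the axial C11 methyl. The step needs reduction of the aldehyde before the ketone and ring closure faster than simple reduction or dimerisation; the aldehyde/ketone reduction-potential gap, high dilution, low temperature and the gem-dimethyl (Thorpe–Ingold) bias should secure this, and neither C6 nor C9 carries a heteroatom that SmI2 could cleave.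

Step 16
Reactants: 26 cis-diol
Product: 27 C8 mesylate
Conditions: MsCl, Et3N, CH2Cl2, −20 → 0 °C
Reagents that add atoms: methanesulfonyl chloride, CS(=O)(=O)Cl
Why: Sulfonylation takes the secondary C8 hydroxyl selectively; the tertiary C7 hydroxyl is too hindered to react and, being cis, cannot displace the mesylate to form an epoxide.

Step 17
Reactants: 27 mesylate
Product: 28 mesylate with free C10 and C3 hydroxyls
Conditions: CSA (cat.), MeOH/CH2Cl2, 0 °C
Reagents that add atoms: none
Why: Acid-catalysed methanolysis removes the two triethylsilyl ethers, while the primary tert-butyldiphenylsilyl ether and the mesylate are stable under these conditions.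

Step 18
Reactants: 28 hydroxy mesylate
Product: 30 C8=C9 enone, via β-mesyloxy ketone 29 (not isolated)
Conditions: Dess–Martin periodinane, CH2Cl2, rt; then DBU, 0 °C → rt
Reagents that add atoms: none
Why: Dess–Martin oxidation of the only free secondary alcohol gives the C10 ketone, which puts the C8 mesylate β to a carbonyl; DBU then effects E1cB elimination to the enone, removing the surplus C8 oxygen while the tertiary C7 carbinol stays.

Step 19
Reactants: 30 enone
Product: 31 saturated ring A ketone
Conditions: H2 (1 atm), Pd/C, EtOAc, rt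
Reagents that add atoms: none
Why: Heterogeneous hydrogenation saturates the enone C=C; no stereocentre is formed and the silyl ether, ketone and tertiary alcohols are untouched.

Step 20
Reactants: 31 silyl ether
Product: 32 (3R,4S)-3-[(3R)-3,5-dihydroxy-3-methylpentyl]-4-hydroxy-2,2,4-trimethylcyclohexan-1-one
Conditions: Bu4NF, THF, 0 °C → rt
Reagents that add atoms: none
Why: Fluoride cleaves the silyl ether and frees the primary alcohol.

Step 21
Reactants: 32 triol ketone; 33 umbelliferone
Product: 34 target
Conditions: PPh3, DIAD, THF, 0 °C → rt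
Reagents that add atoms: umbelliferone (33), O=c1ccc2ccc(O)cc2o1
Why: Mitsunobu etherification: the acidic phenol displaces the activated primary alcohol in an SN2 step; the two tertiary alcohols cannot be activated and no stereocentre is involved.

**Compound list**

1 | (R)-carvone | CC1=CC[C@H](CC1=O)C(C)=C | starting material
2 | iodomethane | CI | starting material
3 | lithium dienolate of 1 (not isolated) | CC1=CC[C@@H](C(C)=C)C=C1O[Li] | intermediate
4 | (5R)-2,6-dimethyl-5-(prop-1-en-2-yl)cyclohex-2-en-1-one (6-methylcarvone, C6 epimers) | CC1=CC[C@@H](C(C)=C)C(C)C1=O | intermediate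
5 | lithium dienolate of 4 (not isolated) | CC1=CC[C@@H](C(C)=C)C(C)=C1O[Li] | intermediate
6 | (5S)-2,6,6-trimethyl-5-(prop-1-en-2-yl)cyclohex-2-en-1-one (6,6-dimethylcarvone) | CC1=CC[C@@H](C(C)=C)C(C)(C)C1=O | intermediate
7 | (4S)-1,3,3-trimethyl-4-(prop-1-en-2-yl)-7-oxabicyclo[4.1.0]heptan-2-one (oxirane epimers) | CC12OC1C[C@@H](C(C)=C)C(C)(C)C2=O | intermediate
8 | epoxy alcohol from ketone reduction of 7 (not isolated) | CC12OC1C[C@@H](C(C)=C)C(C)(C)C2O | intermediate
9 | (4S)-1,3,3-trimethyl-4-(prop-1-en-2-yl)cyclohexane-1,2-diol (diastereomers at C1, C2) | CC1(O)CC[C@@H](C(C)=C)C(C)(C)C1O | intermediate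
10 | (3S)-2,2-dimethyl-6-oxo-3-(prop-1-en-2-yl)heptanal | O=CC(C)(C)[C@H](C(C)=C)CCC(C)=O | intermediate
11 | allylmagnesium bromide | C=CC[Mg]Br | starting material
12 | triisopropyl borate | CC(C)OB(OC(C)C)OC(C)C | starting material
13 | diisopropyl D-(−)-tartrate, (2S,3S) | CC(C)OC(=O)[C@@H](O)[C@H](O)C(=O)OC(C)C | starting material
14 | allylboronic acid (not isolated) | C=CCB(O)O | intermediate
15 | diisopropyl (4S,5S)-2-(prop-2-en-1-yl)-1,3,2-dioxaborolane-4,5-dicarboxylate | C=CCB1O[C@H](C(=O)OC(C)C)[C@@H](C(=O)OC(C)C)O1 | intermediate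
16 | (5S,7R)-7-hydroxy-6,6-dimethyl-5-(prop-1-en-2-yl)dec-9-en-2-one | C=CC[C@@H](O)C(C)(C)[C@H](C(C)=C)CCC(C)=O | intermediate
17 | triethyl phosphonoacetate | CCOC(=O)CP(=O)(OCC)OCC | starting material
18 | ethyl (2E,6S,8R)-8-hydroxy-3,7,7-trimethyl-6-(prop-1-en-2-yl)undeca-2,10-dienoate | C=CC[C@@H](O)C(C)(C)[C@H](C(C)=C)CC/C(C)=C/C(=O)OCC | intermediate
19 | (2E,6S,8R)-3,7,7-trimethyl-6-(prop-1-en-2-yl)undeca-2,10-diene-1,8-diol | C=CC[C@@H](O)C(C)(C)[C@H](C(C)=C)CC/C(C)=C/CO | intermediate
20 | [(2R,3R)-3-[(3S,5R)-5-hydroxy-4,4-dimethyl-3-(prop-1-en-2-yl)oct-7-en-1-yl]-3-methyloxiran-2-yl]methanol | C=CC[C@@H](O)C(C)(C)[C@H](C(C)=C)CC[C@@]1(C)O[C@@H]1CO | intermediate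
21 | (3R,6S,8R)-3,7,7-trimethyl-6-(prop-1-en-2-yl)undec-10-ene-1,3,8-triol | C=CC[C@@H](O)C(C)(C)[C@H](C(C)=C)CC[C@@](C)(O)CCO | intermediate
22 | (3R,6S,8R)-1-(tert-butyldiphenylsilyloxy)-3,7,7-trimethyl-6-(prop-1-en-2-yl)undec-10-ene-3,8-diol | C=CC[C@@H](O)C(C)(C)[C@H](C(C)=C)CC[C@@](C)(O)CCO[Si](C(C)(C)C)(c1ccccc1)c1ccccc1 | intermediate
23 | 3,8-bis(triethylsilyl) ether of 22 | C=CC[C@@H](O[Si](CC)(CC)CC)C(C)(C)[C@H](C(C)=C)CC[C@@](C)(O[Si](CC)(CC)CC)CCO[Si](C(C)(C)C)(c1ccccc1)c1ccccc1 | intermediate
24 | bis(1,2,4-trioxolane) of 23 (not isolated) | C1OC(C[C@@H](O[Si](CC)(CC)CC)C(C)(C)[C@H](C2(C)OCOO2)CC[C@@](C)(O[Si](CC)(CC)CC)CCO[Si](C(C)(C)C)(c2ccccc2)c2ccccc2)OO1 | intermediate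
25 | (3R,5R,8R)-5-acetyl-10-(tert-butyldiphenylsilyloxy)-4,4,8-trimethyl-3,8-bis(triethylsilyloxy)decanal (C8 formyl, C7 acetyl on C6) | O=CC[C@@H](O[Si](CC)(CC)CC)C(C)(C)[C@H](C(C)=O)CC[C@@](C)(O[Si](CC)(CC)CC)CCO[Si](C(C)(C)C)(c1ccccc1)c1ccccc1 | intermediate
26 | (1R,2S,4R,6R)-6-[(3R)-5-(tert-butyldiphenylsilyloxy)-3-methyl-3-(triethylsilyloxy)pentyl]-1,5,5-trimethyl-4-(triethylsilyloxy)cyclohexane-1,2-diol | CC1(C)[C@H](O[Si](CC)(CC)CC)C[C@H](O)[C@](C)(O)[C@@H]1CC[C@@](C)(O[Si](CC)(CC)CC)CCO[Si](C(C)(C)C)(c1ccccc1)c1ccccc1 | intermediate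
27 | C8 (secondary) methanesulfonate of 26 | CC1(C)[C@H](O[Si](CC)(CC)CC)C[C@H](OS(C)(=O)=O)[C@](C)(O)[C@@H]1CC[C@@](C)(O[Si](CC)(CC)CC)CCO[Si](C(C)(C)C)(c1ccccc1)c1ccccc1 | intermediate
28 | 27 with both triethylsilyl groups removed (free C10–OH and C3–OH) | CC1(C)[C@H](O)C[C@H](OS(C)(=O)=O)[C@](C)(O)[C@@H]1CC[C@@](C)(O)CCO[Si](C(C)(C)C)(c1ccccc1)c1ccccc1 | intermediate
29 | C10 ketone with C8 mesylate (not isolated) | CC1(C)C(=O)C[C@H](OS(C)(=O)=O)[C@](C)(O)[C@@H]1CC[C@@](C)(O)CCO[Si](C(C)(C)C)(c1ccccc1)c1ccccc1 | intermediate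
30 | (4S,5R)-5-[(3R)-5-(tert-butyldiphenylsilyloxy)-3-hydroxy-3-methylpentyl]-4-hydroxy-4,6,6-trimethylcyclohex-2-en-1-one | CC1(C)C(=O)C=C[C@](C)(O)[C@@H]1CC[C@@](C)(O)CCO[Si](C(C)(C)C)(c1ccccc1)c1ccccc1 | intermediate
31 | (3R,4S)-3-[(3R)-5-(tert-butyldiphenylsilyloxy)-3-hydroxy-3-methylpentyl]-4-hydroxy-2,2,4-trimethylcyclohexan-1-one | CC1(C)C(=O)CC[C@](C)(O)[C@@H]1CC[C@@](C)(O)CCO[Si](C(C)(C)C)(c1ccccc1)c1ccccc1 | intermediate
32 | (3R,4S)-3-[(3R)-3,5-dihydroxy-3-methylpentyl]-4-hydroxy-2,2,4-trimethylcyclohexan-1-one | CC1(C)C(=O)CC[C@](C)(O)[C@@H]1CC[C@@](C)(O)CCO | intermediate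
33 | umbelliferone (7-hydroxycoumarin) | O=c1ccc2ccc(O)cc2o1 | starting material
34 | 7-{[(3R)-3-hydroxy-5-[(1R,6S)-6-hydroxy-2,2,6-trimethyl-3-oxocyclohexyl]-3-methylpentyl]oxy}-2H-chromen-2-one | CC1(C)C(=O)CC[C@](C)(O)[C@@H]1CC[C@@](C)(O)CCOc1ccc2ccc(=O)oc2c1 | target

**Step count**
Total: 21 steps. Longest linear sequence: 20 steps (steps 1–5 and 7–21; step 6 is a reagent side branch).

**Steps most likely to fail**

1. Step 15. What may go wrong: the ketyl attacks the wrong face of the C7 ketone (giving the C7 epimer of the cis-diol), the carbonyl groups are simply reduced without C–C bond formation, or C6 epimerises before ring closure. Fallback, setting out from diene 23 and returning at 31: ring-closing metathesis of the isopropenyl and allyl termini with second-generation Grubbs catalyst (CH2Cl2, 40 °C) gives the C7=C8 cyclohexene F1. CSA in MeOH removes both triethylsilyl groups to give the homoallylic alcohol diol F2. VO(acac)2/t-BuOOH epoxidation, directed by the homoallylic C10 hydroxyl, puts the oxirane on the face cis to C10–OH and the C6 chain, giving epoxide F3. LiAlH4 opens it trans-diaxially at the secondary C8 (Fürst–Plattner rule), leaving the axial C7 tertiary alcohol in triol F4. Dess–Martin oxidation of the only secondary alcohol (C10) then gives 31.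

2. Step 8. What may go wrong: low E/Z selectivity in the olefination of the methyl ketone; the Z isomer, taken through the D-tartrate epoxidation, would give the C3 epimer. Fallback, setting out from 16 and returning at 21: the geometric isomers are separated and the Z-enoate F5 is used rather than discarded. Reduction with i-Bu2AlH gives the (Z)-allylic alcohol F6. Sharpless epoxidation with the antipodal ligand L-(+)-DET gives the (2S,3R)-epoxy alcohol F7, which has the same C3 configuration as 20 (in the Z isomer methyl and chain are exchanged on C3, so the opposite face must be attacked). NaAlH2(OCH2CH2OMe)2 then opens F7 to the same triol 21, so both isomers converge.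

3. Step 7. What may go wrong: slow addition of the mild boronate to the neopentylic aldehyde and incomplete reagent control at C10; a more reactive allylborane cannot be used while the methyl ketone is present. Fallback, setting out from 10 and returning at 18: NaBH4 in EtOH/CH2Cl2 at −78 °C reduces the aldehyde selectively to the keto alcohol F8. Horner–Wadsworth–Emmons olefination with 17/NaH gives the hydroxy enoate F9, and Dess–Martin oxidation gives the enoate aldehyde F10. With no ketone left, Brown allylation with B-allyldiisopinocampheylborane (the antipode derived from (−)-α-pinene, Re-face attack; Et2O, −78 °C; NaBO3 work-up) gives 18.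

**Further compounds**

F1 | step 15 | C7=C8 cyclohexene from ring-closing metathesis of 23 | CC1=CC[C@@H](O[Si](CC)(CC)CC)C(C)(C)[C@H]1CC[C@@](C)(O[Si](CC)(CC)CC)CCO[Si](C(C)(C)C)(c1ccccc1)c1ccccc1
F2 | step 15 | cyclohexenol diol (C10–OH and C3–OH free) | CC1=CC[C@@H](O)C(C)(C)[C@H]1CC[C@@](C)(O)CCO[Si](C(C)(C)C)(c1ccccc1)c1ccccc1
F3 | step 15 | 7,8-epoxide cis to C10–OH | C[C@]12O[C@H]1C[C@@H](O)C(C)(C)[C@H]2CC[C@@](C)(O)CCO[Si](C(C)(C)C)(c1ccccc1)c1ccccc1
F4 | step 15 | C7, C10, C3 triol (C8 deoxygenated) | CC1(C)[C@H](O)CC[C@](C)(O)[C@@H]1CC[C@@](C)(O)CCO[Si](C(C)(C)C)(c1ccccc1)c1ccccc1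
F5 | step 8 | ethyl (2Z,6S,8R)-8-hydroxy-3,7,7-trimethyl-6-(prop-1-en-2-yl)undeca-2,10-dienoate | C=CC[C@@H](O)C(C)(C)[C@H](C(C)=C)CC/C(C)=C\C(=O)OCC
F6 | step 8 | (2Z,6S,8R)-3,7,7-trimethyl-6-(prop-1-en-2-yl)undeca-2,10-diene-1,8-diol | C=CC[C@@H](O)C(C)(C)[C@H](C(C)=C)CC/C(C)=C\CO
F7 | step 8 | (2S,3R)-2,3-epoxy alcohol (C2 epimer of 20) | C=CC[C@@H](O)C(C)(C)[C@H](C(C)=C)CC[C@@]1(C)O[C@H]1CO
F8 | step 7 | (5S)-7-hydroxy-6,6-dimethyl-5-(prop-1-en-2-yl)heptan-2-one | OCC(C)(C)[C@H](C(C)=C)CCC(C)=O
F9 | step 7 | ethyl (2E,6S)-8-hydroxy-3,7,7-trimethyl-6-(prop-1-en-2-yl)oct-2-enoate | OCC(C)(C)[C@H](C(C)=C)CC/C(C)=C/C(=O)OCC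
F10 | step 7 | ethyl (2E,6S)-3,7,7-trimethyl-8-oxo-6-(prop-1-en-2-yl)oct-2-enoate | O=CC(C)(C)[C@H](C(C)=C)CC/C(C)=C/C(=O)OCC
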